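The route rests on cutting the biaryl bond between C3 of the naphthoquinone ring and C1 of the naphthalene. Both ends are innately matched: naphthalene C1 is the α-carbon ortho to the C2 hydroxyl and para to the C4 methoxyl, and quinone C3 is the only hydrogen-bearing enone carbon, C2 being blocked by methyl. An acid-catalysed dehydrogenative naphthol–quinone coupling therefore unites the unprotected halves, 4-methoxy-7-methylnaphthalene-2,5-diol and 5-methoxy-2-methyl-1,4-naphthoquinone, in one operation: conjugate addition, rearomatisation and reoxidation by a second equivalent of quinone give the target directly. The naphthalenediol comes from methyl orsellinate by a Michael–Dieckmann annulation.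

Key step: step 6

Assumption: the target is written without a configuration at the hindered biaryl axis, so it is planned as the racemate; no stereocentre has to be set.

Step 1
Reactants: 1 plumbagin (5-hydroxy-2-methylnaphthalene-1,4-dione)
Product: 2 5-methoxy-2-methylnaphthalene-1,4-dione
Conditions: MeI, Ag2O, CH2Cl2, rt, dark
Reagents that add atoms: iodomethane, CI
Why: Ag2O-mediated Williamson-type O-methylation of the chelated peri hydroxyl proceeds without free base, which the base-sensitive quinone should tolerate.

Step 2
Reactants: 3 methyl orsellinate (methyl 2,4-dihydroxy-6-methylbenzoate)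
Product: 4 methyl 2-hydroxy-6-methyl-4-[(triisopropylsilyl)oxy]benzoate
Conditions: TIPSCl, imidazole, DMF, 0 °C to rt
Reagents that add atoms: triisopropylsilyl chloride, CC(C)[Si](Cl)(C(C)C)C(C)C
Why: Regioselective silyl ether formation, because the C4 hydroxyl is free whereas the C2 hydroxyl is hydrogen-bonded to the ester carbonyl and shielded by it.

Step 3
Reactants: 4 methyl 2-hydroxy-6-methyl-4-[(triisopropylsilyl)oxy]benzoate
Product: 5 methyl 2-methoxy-6-methyl-4-[(triisopropylsilyl)oxy]benzoate
Conditions: MeI, K2CO3, acetone, reflux
Reagents that add atoms: iodomethane, CI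
Why: Williamson O-methylation of the remaining hydrogen-bonded phenol under anhydrous conditions that the bulky silyl ether should survive; this methyl becomes the C4 methoxyl of the naphthalene.

Step 4
Reactants: 5 methyl 2-methoxy-6-methyl-4-[(triisopropylsilyl)oxy]benzoate; 6 methyl (E)-3-methoxybut-2-enoate
Product: 8 methyl 1-hydroxy-8-methoxy-3-methyl-6-[(triisopropylsilyl)oxy]naphthalene-2-carboxylate, via tetralone keto ester 7 (not isolated)
Conditions: LiN(iPr)2, THF, −78 °C; then 6, −78 °C to rt; aq. HCl
Reagents that add atoms: none
Why: Staunton–Weinreb annulation (tandem Michael addition–Dieckmann condensation): the laterally lithiated ortho-toluate adds to the β-carbon of the β-methoxy enoate, the ester enolate acylates on the neighbouring aryl ester, and loss of methanol from 7 aromatises ring B, by analogy with annulations of orsellinate anions with 4-methoxypyran-2-ones.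

Step 5
Reactants: 8 methyl 1-hydroxy-8-methoxy-3-methyl-6-[(triisopropylsilyl)oxy]naphthalene-2-carboxylate
Product: 10 4-methoxy-7-methylnaphthalene-2,5-diol, via naphthoic acid 9 (not isolated)
Conditions: KOH, EtOH/H2O, reflux, Ar; then aq. HCl, 70 °C
Reagents that add atoms: none
Why: Saponification with concomitant cleavage of the aryl silyl ether, then acid-promoted protodecarboxylation of ortho-hydroxy acid 9, whose carboxyl-bearing carbon is activated by the adjacent C1 hydroxyl and the conjugated C6 hydroxyl (orsellinic-acid-type decarboxylation).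

Step 6
Reactants: 10 4-methoxy-7-methylnaphthalene-2,5-diol; 2 5-methoxy-2-methylnaphthalene-1,4-dione (2.1 equiv)
Product: 12 target quinone 3-(2,5-dihydroxy-4-methoxy-7-methylnaphthalen-1-yl)-5-methoxy-2-methylnaphthalene-1,4-dione, via arylhydroquinone 11 (not isolated)
Conditions: 2 (2.1 equiv, added slowly), (PhO)2P(O)OH (10 mol%), CH2Cl2/HFIP, rt, Ar
Reagents that add atoms: none
Why: The Brønsted acid hydrogen-bonds to a quinone carbonyl of 2 and to the C2 hydroxyl of 10, so that naphthalene C1 attacks quinone C3 in a Friedel–Crafts-type conjugate addition; the adduct rearomatises and enolises to arylhydroquinone 11, which is more electron-rich than the hydroquinone of 2 and should therefore be dehydrogenated by the second equivalent of 2 (quinone–hydroquinone redox exchange). The closest known reaction type is the acid-catalysed arylation of quinones with 2-naphthols followed by reoxidation of the arylhydroquinone. No ring is closed and no stereocentre is formed; the new biaryl axis arises as the racemate. The step needs site selectivity on both partners: in 10 the arenium ion from attack at C1 (α-carbon of ring A) is stabilised by the ortho C2 hydroxyl and the para C4 methoxyl, which should outweigh attack at C3 (β-carbon between two substituents) and at C6 or C8 of ring B, which have only one oxygen donor in an ortho or para position; in 2 only C3 carries hydrogen. The C2 methyl of the quinone should also prevent a second addition and a furan-forming ring closure by the C2 hydroxyl.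

Compound list
1 | plumbagin (5-hydroxy-2-methylnaphthalene-1,4-dione) | CC1=CC(=O)c2c(O)cccc2C1=O | starting material
2 | 5-methoxy-2-methylnaphthalene-1,4-dione (plumbagin methyl ether) | COc1cccc2c1C(=O)C=C(C)C2=O | intermediate
3 | methyl orsellinate (methyl 2,4-dihydroxy-6-methylbenzoate) | COC(=O)c1c(C)cc(O)cc1O | starting material
4 | methyl 2-hydroxy-6-methyl-4-[(triisopropylsilyl)oxy]benzoate | COC(=O)c1c(C)cc(O[Si](C(C)C)(C(C)C)C(C)C)cc1O | intermediate
5 | methyl 2-methoxy-6-methyl-4-[(triisopropylsilyl)oxy]benzoate | COC(=O)c1c(C)cc(O[Si](C(C)C)(C(C)C)C(C)C)cc1OC | intermediate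
6 | methyl (E)-3-methoxybut-2-enoate | CO/C(C)=C/C(=O)OC | starting material
7 | methyl 3,8-dimethoxy-3-methyl-1-oxo-6-[(triisopropylsilyl)oxy]-1,2,3,4-tetrahydronaphthalene-2-carboxylate (present as its lithium enolate, mixture of diastereomers) | COC(=O)C1C(=O)c2c(OC)cc(O[Si](C(C)C)(C(C)C)C(C)C)cc2CC1(C)OC | intermediate
8 | methyl 1-hydroxy-8-methoxy-3-methyl-6-[(triisopropylsilyl)oxy]naphthalene-2-carboxylate | COC(=O)c1c(C)cc2cc(O[Si](C(C)C)(C(C)C)C(C)C)cc(OC)c2c1O | intermediate
9 | 1,6-dihydroxy-8-methoxy-3-methylnaphthalene-2-carboxylic acid | OC(=O)c1c(C)cc2cc(O)cc(OC)c2c1O | intermediate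
10 | 4-methoxy-7-methylnaphthalene-2,5-diol | Cc1cc(O)c2c(OC)cc(O)cc2c1 | intermediate
11 | 3-(2,5-dihydroxy-4-methoxy-7-methylnaphthalen-1-yl)-5-methoxy-2-methylnaphthalene-1,4-diol | COc1cccc2c(O)c(C)c(-c3c(O)cc(OC)c4c(O)cc(C)cc34)c(O)c12 | intermediate
12 | 3-(2,5-dihydroxy-4-methoxy-7-methylnaphthalen-1-yl)-5-methoxy-2-methylnaphthalene-1,4-dione (racemic about the biaryl axis) | COc1cccc2c1C(=O)C(c1c(O)cc(OC)c3c(O)cc(C)cc13)=C(C)C2=O | target

Total step count: 6. Longest linear sequence: 5 steps (steps 2 to 6); step 1 is a one-step side branch.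

Steps most likely to fail

First, step 6, the key coupling. Arylation could be diverted to C3, C6 or C8 of the naphthalenediol, a second quinone could add to the product, or addition to the methyl-substituted quinone could be too slow. The same bond would then be made by a Suzuki–Miyaura coupling.
- Setting out from 10, both hydroxyls are protected with MOMCl and iPr2NEt in CH2Cl2 to give 4-methoxy-2,5-bis(methoxymethoxy)-7-methylnaphthalene F1.
- NBS in MeCN at −20 °C should brominate F1 at C1 to 1-bromo-4-methoxy-2,5-bis(methoxymethoxy)-7-methylnaphthalene F2.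
- Bromine–lithium exchange (n-BuLi, THF, −78 °C), B(OiPr)3 and mild aqueous work-up give [4-methoxy-2,5-bis(methoxymethoxy)-7-methylnaphthalen-1-yl]boronic acid F3.
- Setting out from 2, addition–elimination with Br2 and NaOAc in AcOH gives 3-bromo-5-methoxy-2-methylnaphthalene-1,4-dione F4.
- Coupling of F3 with F4 (Pd(OAc)2, SPhos, K3PO4, toluene/H2O, 80 °C) should give 3-[4-methoxy-2,5-bis(methoxymethoxy)-7-methylnaphthalen-1-yl]-5-methoxy-2-methylnaphthalene-1,4-dione F5.
- HCl in MeOH at 40 °C removes both acetals, and the fallback comes back to the route at 12.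

Second, step 4, the annulation. The benzylic anion could be quenched by proton transfer from the γ-methyl group of 6, or could add too slowly to the electron-rich β-methoxy enoate. The fallback sets out from 5 and uses the plain crotonate, with the oxidation level adjusted afterwards.
- Lithiated 5 (LiN(iPr)2, THF, −78 °C) is treated with methyl crotonate in a Staunton–Weinreb annulation to give racemic methyl 1-hydroxy-8-methoxy-3-methyl-6-[(triisopropylsilyl)oxy]-3,4-dihydronaphthalene-2-carboxylate F6.
- KOH in refluxing aqueous EtOH followed by HCl hydrolyses and decarboxylates the β-keto ester and removes the silyl group, giving racemic 6-hydroxy-8-methoxy-3-methyl-3,4-dihydronaphthalen-1(2H)-one F7.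
- Dehydrogenation over Pd/C in refluxing p-cymene aromatises ring B, and the fallback comes back to the route at 10.

Third, step 5. Saponification of the hindered, hydrogen-bonded ester could stall, or the electron-rich naphtholate could decompose oxidatively in hot alkali. The fallback sets out from 8 and cleaves the ester at the methyl–oxygen bond instead.
- SN2 dealkylation with LiI in refluxing pyridine, acidic work-up and loss of CO2 from the liberated acid should give 8-methoxy-3-methyl-6-[(triisopropylsilyl)oxy]naphthalen-1-ol F8.
- Bu4NF in THF at 0 °C removes the silyl ether under near-neutral, non-oxidising conditions, and the fallback comes back to the route at 10.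

Further compounds
F1 | step 6 | 4-methoxy-2,5-bis(methoxymethoxy)-7-methylnaphthalene | COCOc1cc(OC)c2c(OCOC)cc(C)cc2c1
F2 | step 6 | 1-bromo-4-methoxy-2,5-bis(methoxymethoxy)-7-methylnaphthalene | COCOc1cc(OC)c2c(OCOC)cc(C)cc2c1Br
F3 | step 6 | [4-methoxy-2,5-bis(methoxymethoxy)-7-methylnaphthalen-1-yl]boronic acid | COCOc1cc(OC)c2c(OCOC)cc(C)cc2c1B(O)O
F4 | step 6 | 3-bromo-5-methoxy-2-methylnaphthalene-1,4-dione | COc1cccc2c1C(=O)C(Br)=C(C)C2=O
F5 | step 6 | 3-[4-methoxy-2,5-bis(methoxymethoxy)-7-methylnaphthalen-1-yl]-5-methoxy-2-methylnaphthalene-1,4-dione | COCOc1cc(OC)c2c(OCOC)cc(C)cc2c1C1=C(C)C(=O)c2cccc(OC)c2C1=O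
F6 | step 4 | methyl 1-hydroxy-8-methoxy-3-methyl-6-[(triisopropylsilyl)oxy]-3,4-dihydronaphthalene-2-carboxylate (racemic) | COC(=O)C1=C(O)c2c(OC)cc(O[Si](C(C)C)(C(C)C)C(C)C)cc2CC1C
F7 | step 4 | 6-hydroxy-8-methoxy-3-methyl-3,4-dihydronaphthalen-1(2H)-one (racemic) | CC1CC(=O)c2c(OC)cc(O)cc2C1
F8 | step 5 | 8-methoxy-3-methyl-6-[(triisopropylsilyl)oxy]naphthalen-1-ol | Cc1cc(O)c2c(OC)cc(O[Si](C(C)C)(C(C)C)C(C)C)cc2c1
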